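## Retrosynthetic overview

1. The target comes from a tricyclic ketone by Wittig methylenation of the ring C carbonyl and removal of a silyl ether.
2. Ring C (formed last, with the bridgehead alkene) comes from a Claisen ring expansion of a bridged vinyl lactone after Petasis methylenation.
3. Ring B (formed second) comes from an intramolecular Hosomi–Sakurai addition of a ring A allylsilane to a tethered vinyl ketone, which also sets the cis ring fusion and the ring A exocyclic methylene.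
4. Ring A (formed first) comes from an organocatalytic Michael/aldol annulation of (S)-citronellal with methyl vinyl ketone; SeO2 then installs the (E)-allylic alcohol, and a Mukaiyama–Michael addition sets the next ring centre trans to the side chain.
5. Order of ring formation: A, then B, then C.

Assumption: the (S)-diarylprolinol silyl ether gives the (2S) Michael adduct, as in related enamine additions of aldehydes to enones and nitroalkenes; if the sense were opposite, the (R)-catalyst would be used.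

Abbreviation: SC = (2S,5E)-7-[(tert-butyldiphenylsilyl)oxy]-6-methylhept-5-en-2-yl.

## Route

Step 1
Reactants: 1 (S)-citronellal; 2 methyl vinyl ketone
Product: 4 (4S)-4-[(2S)-6-methylhept-5-en-2-yl]cyclohex-2-en-1-one, via keto aldehyde 3 (not isolated)
Conditions: (S)-α,α-diphenylprolinol trimethylsilyl ether (5 mol %), ethyl 3,4-dihydroxybenzoate (20 mol %), neat, 4 °C; then KOH, n-Bu4NOH (cat.), THF–Et2O–H2O, reflux
Reagents that add atoms: none
Why: Enamine-catalysed Michael addition, in which the catalyst blocks one face of the E-enamine and sets the new (S) centre, is followed by intramolecular aldol condensation (Robinson-type annulation) to close ring A.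

Step 2
Reactants: 4 (4S)-4-[(2S)-6-methylhept-5-en-2-yl]cyclohex-2-en-1-one
Product: 5 (4S)-4-[(2S,5E)-7-hydroxy-6-methylhept-5-en-2-yl]cyclohex-2-en-1-one
Conditions: SeO2 (0.3 equiv), t-BuOOH, salicylic acid (cat.), CH2Cl2, 23 °C
Reagents that add atoms: tert-butyl hydroperoxide, CC(C)(C)OO
Why: Catalytic SeO2 allylic oxidation (ene reaction then [2,3]-sigmatropic shift) attacks only the electron-rich trisubstituted alkene and oxidises the (E)-methyl of the gem-dimethyl terminus, touching no stereocentre.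

Step 3
Reactants: 5 (4S)-4-[(2S,5E)-7-hydroxy-6-methylhept-5-en-2-yl]cyclohex-2-en-1-one
Product: 6 (4S)-4-SC-cyclohex-2-en-1-one
Conditions: TBDPSCl, imidazole, CH2Cl2, 23 °C
Reagents that add atoms: tert-butyl(chloro)diphenylsilane, CC(C)(C)[Si](Cl)(c1ccccc1)c1ccccc1
Why: Silylation of the primary allylic alcohol gives an ether that survives Grignard reagents, Lewis acids and heat and is removed by fluoride in the last step.

Step 4
Reactants: 6 (4S)-4-SC-cyclohex-2-en-1-one; 7 1-[(tert-butyldimethylsilyl)oxy]-1-methoxyethene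
Product: 9 methyl 2-[(1S,6S)-6-SC-3-[(trifluoromethanesulfonyl)oxy]cyclohex-2-en-1-yl]acetate, via silyl enol ether 8 (not isolated)
Conditions: Tf2NH (2 mol %), CH2Cl2, −78 °C; evaporate; CsF, PhNTf2, DME, 23 °C
Reagents that add atoms: N-phenylbis(trifluoromethanesulfonimide), O=S(=O)(N(c1ccccc1)S(=O)(=O)C(F)(F)F)C(F)(F)F
Why: In this Mukaiyama–Michael addition the ketene acetal adds axially anti to the C4 side chain (new centre trans to SC), silyl transfer fixes the enol ether regiochemistry, and the fluoride-released enolate is O-triflated in place.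

Step 5
Reactants: 9 methyl 2-[(1S,6S)-6-SC-3-[(trifluoromethanesulfonyl)oxy]cyclohex-2-en-1-yl]acetate
Product: 10 methyl 2-[(1S,6S)-6-SC-3-[(trimethylsilyl)methyl]cyclohex-2-en-1-yl]acetate
Conditions: Me3SiCH2MgCl, Pd(PPh3)4 (5 mol %), Et2O, 0 → 23 °C
Reagents that add atoms: (trimethylsilyl)methylmagnesium chloride, C[Si](C)(C)C[Mg]Cl
Why: Kumada–Corriu coupling of the enol triflate installs the allylsilane with the double bond fixed toward the ring carbon that must later bond, and the hindered Grignard reagent does not attack the methyl ester at this temperature.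

Step 6
Reactants: 10 methyl 2-[(1S,6S)-6-SC-3-[(trimethylsilyl)methyl]cyclohex-2-en-1-yl]acetate; 11 2-bromo-N-methoxy-N-methylacetamide
Product: 13 methyl (2S)-4-[methoxy(methyl)amino]-4-oxo-2-[(1S,6S)-6-SC-3-[(trimethylsilyl)methyl]cyclohex-2-en-1-yl]butanoate, via lithium enolate 12 (not isolated)
Conditions: LiN(i-Pr)2, THF, −78 °C; then 11, DMPU, −78 → −30 °C
Reagents that add atoms: none
Why: In this ester enolate alkylation (SN2) the 1,3-allylic strain model predicts entry of the electrophile anti to the SC-bearing ring carbon, giving mainly the drawn (2S) epimer, and any C2 epimer is funnelled to the same tricycle by the equilibration in step 10.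

Step 7
Reactants: 13 methyl (2S)-4-[methoxy(methyl)amino]-4-oxo-2-[(1S,6S)-6-SC-3-[(trimethylsilyl)methyl]cyclohex-2-en-1-yl]butanoate
Product: 15 methyl (2S)-4-oxo-2-[(1S,6S)-6-SC-3-[(trimethylsilyl)methyl]cyclohex-2-en-1-yl]hex-5-enoate, via magnesium hemiaminal 14 (not isolated)
Conditions: CH2=CHMgBr, THF, −78 → 0 °C; cold aq. NH4Cl
Reagents that add atoms: vinylmagnesium bromide, C=C[Mg]Br
Why: Weinreb ketone synthesis, in which the chelated tetrahedral adduct stops at mono-addition and the α-branched methyl ester reacts more slowly, releases the vinyl ketone on quench.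

Step 8
Reactants: 15 methyl (2S)-4-oxo-2-[(1S,6S)-6-SC-3-[(trimethylsilyl)methyl]cyclohex-2-en-1-yl]hex-5-enoate
Product: 17 methyl (1S,2S,7S,11S)-8-methylidene-4-oxo-11-SC-bicyclo[5.4.0]undecane-2-carboxylate, via titanium enolate 16 (not isolated)
Conditions: TiCl4, CH2Cl2, −78 °C; aq. NaHCO3
Reagents that add atoms: none
Why: In this intramolecular Hosomi–Sakurai conjugate addition the ring carbon γ to silicon attacks the enone terminus, closing seven-membered ring B and unveiling the exocyclic methylene, and because the tether hangs from the neighbouring stereocentre the new bond forms on the same face, giving the cis ring fusion in a form that cannot epimerise.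

Step 9
Reactants: 17 methyl (1S,2S,7S,11S)-8-methylidene-4-oxo-11-SC-bicyclo[5.4.0]undecane-2-carboxylate
Product: 19 (1S,2S,4S,7S,11S)-4-ethenyl-8-methylidene-11-SC-bicyclo[5.4.0]undecane-2,4-carbolactone, via magnesium alkoxide 18 (not isolated)
Conditions: CH2=CHMgBr, THF, −78 → 23 °C; then NaOMe (cat.), MeOH, 23 °C
Reagents that add atoms: vinylmagnesium bromide, C=C[Mg]Br
Why: Chemoselective Grignard 1,2-addition to the ketone anti to the ester gives a tertiary alkoxide that lactonises across the 1,3-positions of ring B, and NaOMe lets any adduct of the opposite face close after C2 epimerisation to the lactone bridged on the other face, which converges in step 10.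

Step 10
Reactants: 19 (1S,2S,4S,7S,11S)-4-ethenyl-8-methylidene-11-SC-bicyclo[5.4.0]undecane-2,4-carbolactone
Product: 21 tricyclic ketone (TBDPS ether of the target carrying C=O in place of the ring C exocyclic C=CH2), via enol ether 20 (not isolated)
Conditions: Cp2TiMe2, toluene, 70 °C; filter through basic Al2O3; o-xylene, 180 °C (sealed tube); then NaOMe (cat.), MeOH, 23 °C
Reagents that add atoms: dimethyltitanocene, C[Ti](C)(C1C=CC=C1)C1C=CC=C1
Why: Petasis methylenation of the lactone carbonyl gives an allyl vinyl ether whose Claisen rearrangement (ring expansion of the 2-methylene-5-vinyltetrahydrofuran unit) forms ring C with the bridgehead alkene and the ketone, and NaOMe then equilibrates the α-bridgehead centre to the expected more stable isomer with ring A on the face of ring B away from ring C, as in the target.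

Step 11
Reactants: 21 tricyclic ketone
Product: 22 TBDPS ether of the target
Conditions: Ph3PCH3Br, KOt-Bu, toluene, 23 → 80 °C
Reagents that add atoms: methyltriphenylphosphonium bromide, C[P+](c1ccccc1)(c1ccccc1)c1ccccc1.[Br-]
Why: Wittig methylenation of the only carbonyl group installs the second exocyclic methylene, the α-centre already being at its thermodynamic configuration.

Step 12
Reactants: 22 TBDPS ether of the target
Product: 23 target CNP0264710.1
Conditions: n-Bu4NF, THF, 23 °C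
Reagents that add atoms: none
Why: Fluoride-mediated desilylation frees the primary allylic alcohol without touching the four alkenes or any stereocentre.

## Compound list

1 | (S)-citronellal [(3S)-3,7-dimethyloct-6-enal] | O=CC[C@@H](C)CCC=C(C)C | starting material
2 | methyl vinyl ketone (but-3-en-2-one) | CC(=O)C=C | starting material
3 | (2S)-2-[(2S)-6-methylhept-5-en-2-yl]-5-oxohexanal | O=C[C@H]([C@@H](C)CCC=C(C)C)CCC(C)=O | intermediate
4 | (4S)-4-[(2S)-6-methylhept-5-en-2-yl]cyclohex-2-en-1-one | O=C1CC[C@@H]([C@@H](C)CCC=C(C)C)C=C1 | intermediate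
5 | (4S)-4-[(2S,5E)-7-hydroxy-6-methylhept-5-en-2-yl]cyclohex-2-en-1-one | O=C1CC[C@@H]([C@@H](C)CC/C=C(\C)CO)C=C1 | intermediate
6 | (4S)-4-SC-cyclohex-2-en-1-one | O=C1CC[C@@H]([C@@H](C)CC/C=C(\C)CO[Si](c2ccccc2)(c2ccccc2)C(C)(C)C)C=C1 | intermediate
7 | 1-[(tert-butyldimethylsilyl)oxy]-1-methoxyethene | C=C(OC)O[Si](C)(C)C(C)(C)C | starting material
8 | methyl 2-[(1S,6S)-3-[(tert-butyldimethylsilyl)oxy]-6-SC-cyclohex-2-en-1-yl]acetate | COC(=O)C[C@@H]1C=C(O[Si](C)(C)C(C)(C)C)CC[C@H]1[C@@H](C)CC/C=C(\C)CO[Si](c1ccccc1)(c1ccccc1)C(C)(C)C | intermediate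
9 | methyl 2-[(1S,6S)-6-SC-3-[(trifluoromethanesulfonyl)oxy]cyclohex-2-en-1-yl]acetate | COC(=O)C[C@@H]1C=C(OS(=O)(=O)C(F)(F)F)CC[C@H]1[C@@H](C)CC/C=C(\C)CO[Si](c1ccccc1)(c1ccccc1)C(C)(C)C | intermediate
10 | methyl 2-[(1S,6S)-6-SC-3-[(trimethylsilyl)methyl]cyclohex-2-en-1-yl]acetate | COC(=O)C[C@@H]1C=C(C[Si](C)(C)C)CC[C@H]1[C@@H](C)CC/C=C(\C)CO[Si](c1ccccc1)(c1ccccc1)C(C)(C)C | intermediate
11 | 2-bromo-N-methoxy-N-methylacetamide | CON(C)C(=O)CBr | starting material
12 | lithium ester enolate of 10 (O–Li trans to the ring) | [Li]O/C(OC)=C/[C@@H]1C=C(C[Si](C)(C)C)CC[C@H]1[C@@H](C)CC/C=C(\C)CO[Si](c1ccccc1)(c1ccccc1)C(C)(C)C | intermediate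
13 | methyl (2S)-4-[methoxy(methyl)amino]-4-oxo-2-[(1S,6S)-6-SC-3-[(trimethylsilyl)methyl]cyclohex-2-en-1-yl]butanoate | COC(=O)[C@@H](CC(=O)N(C)OC)[C@@H]1C=C(C[Si](C)(C)C)CC[C@H]1[C@@H](C)CC/C=C(\C)CO[Si](c1ccccc1)(c1ccccc1)C(C)(C)C | intermediate
14 | bromomagnesium hemiaminal of 13 (vinyl added to the amide carbonyl; hemiaminal carbon undefined) | COC(=O)[C@@H](CC(O[Mg]Br)(C=C)N(C)OC)[C@@H]1C=C(C[Si](C)(C)C)CC[C@H]1[C@@H](C)CC/C=C(\C)CO[Si](c1ccccc1)(c1ccccc1)C(C)(C)C | intermediate
15 | methyl (2S)-4-oxo-2-[(1S,6S)-6-SC-3-[(trimethylsilyl)methyl]cyclohex-2-en-1-yl]hex-5-enoate | COC(=O)[C@@H](CC(=O)C=C)[C@@H]1C=C(C[Si](C)(C)C)CC[C@H]1[C@@H](C)CC/C=C(\C)CO[Si](c1ccccc1)(c1ccccc1)C(C)(C)C | intermediate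
16 | trichlorotitanium enolate of 17 (C4=C5, O–TiCl3 on C4) | C=C1CC[C@@H]([C@@H](C)CC/C=C(\C)CO[Si](c3ccccc3)(c3ccccc3)C(C)(C)C)[C@H]2[C@@H]1CC=C(O[Ti](Cl)(Cl)Cl)C[C@@H]2C(=O)OC | intermediate
17 | methyl (1S,2S,7S,11S)-8-methylidene-4-oxo-11-SC-bicyclo[5.4.0]undecane-2-carboxylate (cis-fused) | C=C1CC[C@@H]([C@@H](C)CC/C=C(\C)CO[Si](c3ccccc3)(c3ccccc3)C(C)(C)C)[C@H]2[C@@H]1CCC(=O)C[C@@H]2C(=O)OC | intermediate
18 | bromomagnesium alkoxide of methyl (1S,2S,4S,7S,11S)-4-ethenyl-4-hydroxy-8-methylidene-11-SC-bicyclo[5.4.0]undecane-2-carboxylate | C=C1CC[C@@H]([C@@H](C)CC/C=C(\C)CO[Si](c3ccccc3)(c3ccccc3)C(C)(C)C)[C@H]2[C@@H]1CC[C@@](O[Mg]Br)(C=C)C[C@@H]2C(=O)OC | intermediate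
19 | (1S,2S,4S,7S,11S)-4-ethenyl-8-methylidene-11-SC-bicyclo[5.4.0]undecane-2,4-carbolactone (bridged γ-lactone) | C=C1CC[C@@H]([C@@H](C)CC/C=C(\C)CO[Si](c4ccccc4)(c4ccccc4)C(C)(C)C)[C@H]2[C@@H]1CC[C@@]3(C=C)C[C@@H]2C(=O)O3 | intermediate
20 | exocyclic enol ether of 19 (lactone C=O replaced by C=CH2) | C=C1CC[C@@H]([C@@H](C)CC/C=C(\C)CO[Si](c4ccccc4)(c4ccccc4)C(C)(C)C)[C@H]2[C@@H]1CC[C@@]3(C=C)C[C@@H]2C(=C)O3 | intermediate
21 | tricyclic ketone: ring A cis-fused to bicyclo[4.4.1]undec-1-en-5-one, TBDPS ether of the target with C=O in place of the ring C exocyclic C=CH2 | C=C1CC[C@@H]([C@@H](C)CC/C=C(\C)CO[Si](c3ccccc3)(c3ccccc3)C(C)(C)C)[C@H]2[C@@H]1CCC1=CCCC(=O)[C@H]2C1 | intermediate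
22 | TBDPS ether of the target | C=C1CC[C@@H]([C@@H](C)CC/C=C(\C)CO[Si](c3ccccc3)(c3ccccc3)C(C)(C)C)[C@H]2[C@@H]1CCC1=CCCC(=C)[C@H]2C1 | intermediate
23 | target CNP0264710.1 (all five stereocentres S, side-chain alkene E) | C=C1CC[C@@H]([C@@H](C)CC/C=C(\C)CO)[C@H]2[C@@H]1CCC1=CCCC(=C)[C@H]2C1 | target

## Step count and risk

Total step count: 12. Longest linear sequence: 12 steps (1 to 23); every other input is bought.

The three steps most likely to fail:

Step 8 (ring B closure). The allylsilane may add 1,2 to the ketone to give a five-membered carbinol, or may simply lose silicon. The fallback sets out from 8, this time isolated, and comes back at 17. LiN(i-Pr)2 converts 8 into the lithium enolate F1, which is alkylated with 11 to the Weinreb amide F2. CH2=CHMgBr gives, through the magnesium hemiaminal F3, the vinyl ketone F4. Catalytic Tf2NH then triggers an intramolecular Mukaiyama–Michael addition of the ring A silyl enol ether; aldol addition to the ketone is reversible there while conjugate addition is not. Silyl transfer delivers the cis-fused keto silyl enol ether F5, in which the ring B ketone is masked. Cp2TiMe2 methylenates the one free ketone without base to the methylidene silyl enol ether F6, and dilute HCl in THF hydrolyses the enol ether to 17.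

Step 10 (bridged Claisen ring expansion). The enol ether may isomerise into the ring or fail to rearrange to the strained bridgehead alkene. The fallback sets out from 17 and comes back at 21. Ph3PCH3Br with KOt-Bu gives the dimethylidene ester F7, and Me(MeO)NH·HCl with i-PrMgCl converts it into the Weinreb amide F8. CH2=CHCH2CH2MgBr gives, through the magnesium hemiaminal F9, the butenyl ketone F10. Ring-closing metathesis (second-generation Hoveyda–Grubbs catalyst, toluene, 80 °C, high dilution) between the ring B methylene and the terminal vinyl group then closes ring C to 21, and the NaOMe equilibration is applied as in step 10.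

Step 2 (allylic oxidation). Over-oxidation to the enal and oxidation next to the enone carbonyl may erode the yield. The fallback sets out from 4 and comes back at 5. Cross-metathesis of 4 with 2-methylprop-2-enal (second-generation Hoveyda–Grubbs catalyst, CH2Cl2, 40 °C) gives the enal F11 with (E) geometry. NaBH4 in EtOH–CH2Cl2 at −78 °C then reduces the aldehyde in preference to the ring enone and gives 5.

Further compounds

F1 | step 8 | lithium ester enolate of 8 | [Li]O/C(OC)=C/[C@@H]1C=C(O[Si](C)(C)C(C)(C)C)CC[C@H]1[C@@H](C)CC/C=C(\C)CO[Si](c1ccccc1)(c1ccccc1)C(C)(C)C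
F2 | step 8 | methyl (2S)-2-[(1S,6S)-3-[(tert-butyldimethylsilyl)oxy]-6-SC-cyclohex-2-en-1-yl]-4-[methoxy(methyl)amino]-4-oxobutanoate | COC(=O)[C@@H](CC(=O)N(C)OC)[C@@H]1C=C(O[Si](C)(C)C(C)(C)C)CC[C@H]1[C@@H](C)CC/C=C(\C)CO[Si](c1ccccc1)(c1ccccc1)C(C)(C)C
F3 | step 8 | bromomagnesium hemiaminal of F2 | COC(=O)[C@@H](CC(O[Mg]Br)(C=C)N(C)OC)[C@@H]1C=C(O[Si](C)(C)C(C)(C)C)CC[C@H]1[C@@H](C)CC/C=C(\C)CO[Si](c1ccccc1)(c1ccccc1)C(C)(C)C
F4 | step 8 | methyl (2S)-2-[(1S,6S)-3-[(tert-butyldimethylsilyl)oxy]-6-SC-cyclohex-2-en-1-yl]-4-oxohex-5-enoate | COC(=O)[C@@H](CC(=O)C=C)[C@@H]1C=C(O[Si](C)(C)C(C)(C)C)CC[C@H]1[C@@H](C)CC/C=C(\C)CO[Si](c1ccccc1)(c1ccccc1)C(C)(C)C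
F5 | step 8 | methyl (1S,2S,7S,11S)-4-[(tert-butyldimethylsilyl)oxy]-8-oxo-11-SC-bicyclo[5.4.0]undec-4-ene-2-carboxylate | O=C1CC[C@@H]([C@@H](C)CC/C=C(\C)CO[Si](c3ccccc3)(c3ccccc3)C(C)(C)C)[C@H]2[C@@H]1CC=C(O[Si](C)(C)C(C)(C)C)C[C@@H]2C(=O)OC
F6 | step 8 | methyl (1S,2S,7S,11S)-4-[(tert-butyldimethylsilyl)oxy]-8-methylidene-11-SC-bicyclo[5.4.0]undec-4-ene-2-carboxylate | C=C1CC[C@@H]([C@@H](C)CC/C=C(\C)CO[Si](c3ccccc3)(c3ccccc3)C(C)(C)C)[C@H]2[C@@H]1CC=C(O[Si](C)(C)C(C)(C)C)C[C@@H]2C(=O)OC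
F7 | step 10 | methyl (1S,2S,7S,11S)-4,8-dimethylidene-11-SC-bicyclo[5.4.0]undecane-2-carboxylate | C=C1CC[C@@H]([C@@H](C)CC/C=C(\C)CO[Si](c3ccccc3)(c3ccccc3)C(C)(C)C)[C@H]2[C@@H]1CCC(=C)C[C@@H]2C(=O)OC
F8 | step 10 | N-methoxy-N-methyl amide corresponding to F7 | C=C1CC[C@@H]([C@@H](C)CC/C=C(\C)CO[Si](c3ccccc3)(c3ccccc3)C(C)(C)C)[C@H]2[C@@H]1CCC(=C)C[C@@H]2C(=O)N(C)OC
F9 | step 10 | bromomagnesium hemiaminal of F8 (but-3-enyl added to the amide carbonyl) | C=C1CC[C@@H]([C@@H](C)CC/C=C(\C)CO[Si](c3ccccc3)(c3ccccc3)C(C)(C)C)[C@H]2[C@@H]1CCC(=C)C[C@@H]2C(O[Mg]Br)(CCC=C)N(C)OC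
F10 | step 10 | but-3-enyl ketone: 1-[(1S,2S,7S,11S)-4,8-dimethylidene-11-SC-bicyclo[5.4.0]undecan-2-yl]pent-4-en-1-one | C=C1CC[C@@H]([C@@H](C)CC/C=C(\C)CO[Si](c3ccccc3)(c3ccccc3)C(C)(C)C)[C@H]2[C@@H]1CCC(=C)C[C@@H]2C(=O)CCC=C
F11 | step 2 | (4S)-4-[(2S,5E)-6-methyl-7-oxohept-5-en-2-yl]cyclohex-2-en-1-one | O=C1CC[C@@H]([C@@H](C)CC/C=C(\C)C=O)C=C1
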